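**Retrosynthetic overview**
1. The 12-membered ring is opened at both C11–C15′ bonds, giving two identical trienoates 18 (head-to-tail cyclodimerisation, last ring formed).
2. 18 comes from acetoxy dienone 11: C15 by vinylogous acyl substitution, C11–C13 by a pyruvate aldol condensation at C7.
3. Cyclopropane and cyclopentene are cut together (C1–C3 and C2–C3) to the 1,5-enyne acetate 9 on an intact six-membered ring (gold-catalysed acyloxy shift/cyclopropanation).
4. The C9/C10 pair comes from a vinyl semipinacol shift in epoxy alcohol 5, made by asymmetric vinylation of quinone monoketal 2 from phenol 1.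
5. Ring order: six-membered ring (dearomatised arene) → cyclopropane and five-membered ring in one step → macrocycle.

Assumption: tricyclic compounds are named with lindenane numbering (cyclopropane C1–C2–C3, C4 carrying C15, C5–C10, C14 methyl on C10, side chain C11–C13), TBS = tert-butyldimethylsilyl, and centres or alkene geometries that are destroyed later (C1 of 8/9, C7/C11 of 16/17, C11 of 19, C7=C11 of 18) are left undefined.

**Step 1**
Reactants: 1 4-methoxy-2-methylphenol
Product: 2 4,4-dimethoxy-2-methylcyclohexa-2,5-dien-1-one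
Conditions: PhI(OAc)2 (1.1 equiv), MeOH, 0 °C
Reagents that add atoms: methanol, CO
Why: Hypervalent-iodine oxidative dearomatisation of a para-alkoxyphenol in methanol traps the phenoxenium ion at the methoxy-bearing carbon and gives the p-quinone monoketal (no stereocentre).

**Step 2**
Reactants: 2 4,4-dimethoxy-2-methylcyclohexa-2,5-dien-1-one; 3 vinylmagnesium bromide
Product: 5 (1S,2R,6R)-5,5-dimethoxy-1-methyl-2-vinyl-7-oxabicyclo[4.1.0]hept-3-en-2-ol, via dienol 4 (not isolated)
Conditions: 3 (3.2 equiv), ZnCl2 (1.6 equiv), 1,4-dioxane, toluene, 0 °C [gives Zn(CH=CH2)2]; Ti(OiPr)4 (1.2 equiv), trans-1,2-bis(2-hydroxybornane-10-sulfonamido)cyclohexane (10 mol %, enantiomer giving the R carbinol), rt; then t-BuOOH (decane), 0 °C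
Reagents that add atoms: vinylmagnesium bromide 3 (via divinylzinc), C=C[Mg]Br; tert-butyl hydroperoxide, CC(C)(C)OO
Why: Titanium/bis(sulfonamide)-diol-catalysed enantioselective 1,2-addition of the vinylzinc reagent (catalytic asymmetric ketone vinylation) distinguishes the methyl-bearing from the unsubstituted alkenyl arm and sets the carbinol centre (R), after which the titanium alkoxide directs t-BuOOH to the syn face of the trisubstituted allylic alkene (hydroxyl-directed epoxidation), placing the epoxide cis to the hydroxyl.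

**Step 3**
Reactants: 5 (1S,2R,6R)-5,5-dimethoxy-1-methyl-2-vinyl-7-oxabicyclo[4.1.0]hept-3-en-2-ol
Product: 6 (5R,6R)-5-(tert-butyldimethylsilyloxy)-4,4-dimethoxy-6-methyl-6-vinylcyclohex-2-en-1-one
Conditions: TBSOTf (1.2 equiv), 2,6-lutidine (2 equiv), CH2Cl2, −78 °C
Reagents that add atoms: tert-butyldimethylsilyl triflate, CC(C)(C)[Si](C)(C)OS(=O)(=O)C(F)(F)F
Why: Silyl-triflate-promoted semipinacol rearrangement of the 2,3-epoxy alcohol moves the vinyl group, which lies anti to the epoxide C–O bond, onto the methyl-bearing carbon with inversion while the silylated oxygen stays on its carbon, so the quaternary centre (methyl cis to OTBS, vinyl trans) and the silyloxy centre are set stereospecifically and the enone is regenerated.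

**Step 4**
Reactants: 6 (5R,6R)-5-(tert-butyldimethylsilyloxy)-4,4-dimethoxy-6-methyl-6-vinylcyclohex-2-en-1-one; 7 ethynylmagnesium bromide
Product: 9 (5R,6R)-5-(tert-butyldimethylsilyloxy)-1-ethynyl-4,4-dimethoxy-6-methyl-6-vinylcyclohex-2-en-1-yl acetate (both C1 epimers), via alkoxide 8 (not isolated)
Conditions: 7 (1.5 equiv), THF, 0 °C; then Ac2O (3 equiv), DMAP (cat.), 0 °C to rt
Reagents that add atoms: ethynylmagnesium bromide 7, C#C[Mg]Br; acetic anhydride, CC(=O)OC(C)=O
Why: Grignard 1,2-addition of the acetylide to the non-enolisable enone carbonyl followed by O-acetylation of the magnesium alkoxide gives the tertiary propargylic acetate, whose new centre is an inconsequential epimer mixture because it becomes sp2 in step 5.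

**Step 5**
Reactants: 9 (5R,6R)-5-(tert-butyldimethylsilyloxy)-1-ethynyl-4,4-dimethoxy-6-methyl-6-vinylcyclohex-2-en-1-yl acetate
Product: 11 (1R,3S,9R,10S)-4-acetoxy-9-(tert-butyldimethylsilyloxy)-11,12,13,15-tetranorlindena-4,6-dien-8-one, via ketal 10 (not isolated)
Conditions: Ph3PAuNTf2 (2 mol %), CH2Cl2, 0 °C to rt; then p-TsOH·H2O (5 mol %), acetone–H2O, 0 °C
Reagents that add atoms: water, O
Why: Gold-catalysed 1,2-acyloxy migration generates a vinyl gold carbenoid at C3 that cyclopropanates the C10 vinyl group (Ohloff–Rautenstrauch-type 1,5-enyne cycloisomerisation), closing cyclopropane and cyclopentene in one event with the new CH2 syn to the C10 methyl and away from the bulkier C9(OTBS)/C8-ketal branch, which sets C1 (R) and C3 (S), and mild acid then unmasks the C8 ketone.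

**Step 6**
Reactants: 11 (1R,3S,9R,10S)-4-acetoxy-9-(tert-butyldimethylsilyloxy)-11,12,13,15-tetranorlindena-4,6-dien-8-one; 12 (trimethylsilyl)methylmagnesium chloride
Product: 14 (1R,3S,9R,10S)-9-(tert-butyldimethylsilyloxy)-11,12,13-trinorlindena-4(15),5-dien-8-one, via allylsilane 13 (not isolated)
Conditions: 12 (1.5 equiv), CuBr·SMe2 (20 mol %), THF, −78 to −40 °C; then AcOH (4 equiv), Bu4NF (1.2 equiv), −78 °C
Reagents that add atoms: (trimethylsilyl)methylmagnesium chloride 12, C[Si](C)(C)C[Mg]Cl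
Why: Copper-catalysed 1,6-addition–elimination at the acetoxy-bearing carbon (vinylogous acyl substitution) installs C15 as an allylsilane, and buffered fluoride then cleaves the activated C–Si bond to a trienolate that is protonated kinetically at C7 (deconjugative protodesilylation), giving the 4(15),5-diene ketone without any new stereocentre.

**Step 7**
Reactants: 14 (1R,3S,9R,10S)-9-(tert-butyldimethylsilyloxy)-11,12,13-trinorlindena-4(15),5-dien-8-one; 15 methyl pyruvate
Product: 18 methyl (1R,3S,9R,10S)-9-(tert-butyldimethylsilyloxy)-8-oxolindena-4(15),5,7(11)-trien-12-oate (E/Z mixture), via lithium aldolate 16 (not isolated), via aldol acetate 17 (not isolated)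
Conditions: LiN(SiMe3)2 (1.05 equiv), THF, −78 °C; 15 (1.3 equiv); Ac2O (2 equiv), −78 to 0 °C; then Et3N (3 equiv), DMAP (cat.), 0 °C; used at once
Reagents that add atoms: methyl pyruvate 15, CC(=O)C(=O)OC
Why: Enolisation at the doubly activated C7 methylene, α-selective aldol addition of the lithium trienolate to the ketone carbonyl of methyl pyruvate, acetylation and E1cB elimination (aldol condensation) give the 7(11)-alkylidene, the C7/C11 centres of 16 and 17 being transient and the alkene geometry irrelevant for step 8.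

**Step 8**
Reactants: 18 methyl (1R,3S,9R,10S)-9-(tert-butyldimethylsilyloxy)-8-oxolindena-4(15),5,7(11)-trien-12-oate (two molecules)
Product: 21 9,9′-bis-O-(tert-butyldimethylsilyl)cycloshizukaol A, via iodo enolate 19 (not isolated), via linear enolate 20 (not isolated)
Conditions: MgI2 (1.0 equiv), toluene–Et2O, 0 °C to rt, slow addition of 18 (final 2 mM)
Reagents that add atoms: none
Why: Proposed new method: iodide adds in a 1,8-sense to the unhindered C15 methylene of the MgI2-activated trienoate to give an ester magnesium enolate chelated between O8 and O12 that is also an allylic iodide (19), its C11 adds to C15 of a second activated triene (20), and the successor enolate closes the 12-membered ring by SN2 displacement of the allylic iodide, returning MgI2; the chelate holds ester and ketone cis and both C–C bonds are expected to form on the α face opposite the C14 methyl, the cyclopropane CH2 and the C9 OTBS group, which gives 11R,11′R, while the polarity (nucleophilic C11, electrophilic C15) enforces head-to-tail union; the closest known reactions are MgI2- or TiCl4/Bu4NI-triggered halo-Michael–aldol (iodide-mediated Morita–Baylis–Hillman) processes, Rauhut–Currier dimerisations and the [6+6] dimerisation of p-quinodimethanes to [2.2]paracyclophanes.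

**Step 9**
Reactants: 21 9,9′-bis-O-(tert-butyldimethylsilyl)cycloshizukaol A
Product: 22 cycloshizukaol A
Conditions: HF·pyridine, THF–pyridine, 0 °C to rt
Reagents that add atoms: none
Why: Fluoride cleavage of the two secondary silyl ethers (desilylation) under buffered conditions leaves the α-ketols, dienones, cyclopropanes and methyl esters untouched and changes no stereocentre.

**Compound list**
1 | 4-methoxy-2-methylphenol | COc1ccc(O)c(C)c1 | starting material
2 | 4,4-dimethoxy-2-methylcyclohexa-2,5-dien-1-one | COC1(OC)C=CC(=O)C(C)=C1 | intermediate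
3 | vinylmagnesium bromide | C=C[Mg]Br | starting material
4 | (R)-4,4-dimethoxy-2-methyl-1-vinylcyclohexa-2,5-dien-1-ol (present as its metal alkoxide) | C=C[C@@]1(O)C=CC(OC)(OC)C=C1C | intermediate
5 | (1S,2R,6R)-5,5-dimethoxy-1-methyl-2-vinyl-7-oxabicyclo[4.1.0]hept-3-en-2-ol | C=C[C@@]1(O)C=CC(OC)(OC)[C@@H]2O[C@]12C | intermediate
6 | (5R,6R)-5-(tert-butyldimethylsilyloxy)-4,4-dimethoxy-6-methyl-6-vinylcyclohex-2-en-1-one | O=C1C=CC(OC)(OC)[C@H](O[Si](C)(C)C(C)(C)C)[C@@]1(C)C=C | intermediate
7 | ethynylmagnesium bromide | C#C[Mg]Br | starting material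
8 | bromomagnesium (5R,6R)-5-(tert-butyldimethylsilyloxy)-1-ethynyl-4,4-dimethoxy-6-methyl-6-vinylcyclohex-2-en-1-olate (C1 epimers) | C#CC1(O[Mg]Br)C=CC(OC)(OC)[C@H](O[Si](C)(C)C(C)(C)C)[C@@]1(C)C=C | intermediate
9 | (5R,6R)-5-(tert-butyldimethylsilyloxy)-1-ethynyl-4,4-dimethoxy-6-methyl-6-vinylcyclohex-2-en-1-yl acetate (C1 epimers) | C#CC1(OC(C)=O)C=CC(OC)(OC)[C@H](O[Si](C)(C)C(C)(C)C)[C@@]1(C)C=C | intermediate
10 | (1R,3S,9R,10S)-4-acetoxy-9-(tert-butyldimethylsilyloxy)-8,8-dimethoxy-11,12,13,15-tetranorlindena-4,6-diene | CC(=O)OC1=C2C=CC(OC)(OC)[C@H](O[Si](C)(C)C(C)(C)C)[C@@]2(C)[C@@H]2C[C@H]12 | intermediate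
11 | (1R,3S,9R,10S)-4-acetoxy-9-(tert-butyldimethylsilyloxy)-11,12,13,15-tetranorlindena-4,6-dien-8-one | CC(=O)OC1=C2C=CC(=O)[C@H](O[Si](C)(C)C(C)(C)C)[C@@]2(C)[C@@H]2C[C@H]12 | intermediate
12 | (trimethylsilyl)methylmagnesium chloride | C[Si](C)(C)C[Mg]Cl | starting material
13 | (1R,3S,9R,10S)-9-(tert-butyldimethylsilyloxy)-15-(trimethylsilyl)-11,12,13-trinorlindena-4,6-dien-8-one | C[Si](C)(C)CC1=C2C=CC(=O)[C@H](O[Si](C)(C)C(C)(C)C)[C@@]2(C)[C@@H]2C[C@H]12 | intermediate
14 | (1R,3S,9R,10S)-9-(tert-butyldimethylsilyloxy)-11,12,13-trinorlindena-4(15),5-dien-8-one | C=C1C2=CCC(=O)[C@H](O[Si](C)(C)C(C)(C)C)[C@@]2(C)[C@@H]2C[C@H]12 | intermediate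
15 | methyl pyruvate | CC(=O)C(=O)OC | starting material
16 | lithium alkoxide of methyl (1R,3S,9R,10S)-9-(tert-butyldimethylsilyloxy)-11-hydroxy-8-oxolindena-4(15),5-dien-12-oate (C7/C11 epimers) | C=C1C2=CC(C(C)(O[Li])C(=O)OC)C(=O)[C@H](O[Si](C)(C)C(C)(C)C)[C@@]2(C)[C@@H]2C[C@H]12 | intermediate
17 | methyl (1R,3S,9R,10S)-11-acetoxy-9-(tert-butyldimethylsilyloxy)-8-oxolindena-4(15),5-dien-12-oate (C7/C11 epimers) | C=C1C2=CC(C(C)(OC(C)=O)C(=O)OC)C(=O)[C@H](O[Si](C)(C)C(C)(C)C)[C@@]2(C)[C@@H]2C[C@H]12 | intermediate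
18 | methyl (1R,3S,9R,10S)-9-(tert-butyldimethylsilyloxy)-8-oxolindena-4(15),5,7(11)-trien-12-oate (E/Z mixture) | C=C1C2=CC(=C(C)C(=O)OC)C(=O)[C@H](O[Si](C)(C)C(C)(C)C)[C@@]2(C)[C@@H]2C[C@H]12 | intermediate
19 | iodomagnesium ester enolate of methyl (1R,3S,9R,10S)-9-(tert-butyldimethylsilyloxy)-15-iodo-8-oxolindena-4,6-dien-12-oate | ICC1=C2C=C(C(C)=C(OC)O[Mg]I)C(=O)[C@H](O[Si](C)(C)C(C)(C)C)[C@@]2(C)[C@@H]2C[C@H]12 | intermediate
20 | open-chain dimer: unit A (15-iodo, quaternary 11R) joined C11–C15′ to unit B (iodomagnesium ester enolate) | ICC1=C2C=C([C@](C)(C(=O)OC)CC3=C4C=C(C(C)=C(OC)O[Mg]I)C(=O)[C@H](O[Si](C)(C)C(C)(C)C)[C@@]4(C)[C@@H]4C[C@H]34)C(=O)[C@H](O[Si](C)(C)C(C)(C)C)[C@@]2(C)[C@@H]2C[C@H]12 | intermediate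
21 | 9,9′-bis-O-(tert-butyldimethylsilyl)cycloshizukaol A | COC(=O)[C@]1(C)CC2=C3C=C(C(=O)[C@H](O[Si](C)(C)C(C)(C)C)[C@@]3(C)[C@@H]3C[C@H]23)[C@](C)(C(=O)OC)CC2=C3C=C1C(=O)[C@H](O[Si](C)(C)C(C)(C)C)[C@@]3(C)[C@@H]1C[C@H]21 | intermediate
22 | cycloshizukaol A | COC(=O)[C@]1(C)CC2=C3C=C(C(=O)[C@H](O)[C@@]3(C)[C@@H]3C[C@H]23)[C@](C)(C(=O)OC)CC2=C3C=C1C(=O)[C@H](O)[C@@]3(C)[C@@H]1C[C@H]21 | target

**Totals**
Total step count: 9. Longest linear sequence: 9 steps (1 → 22).

**Three steps most likely to fail**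

Step 8 (cyclodimerisation). Oligomers, [4+2] dimers of the cisoid diene, or the wrong C11 configuration are all possible; the facial bias at C11 rests only on the chelate model. Fallback, setting out from 18 and coming back at 21: 18 is first captured as a stable bifunctional monomer by 1,8-hydrobromination (HBr in AcOH, CH2Cl2, −40 °C), giving methyl (1R,3S,9R,10S)-15-bromo-9-(tert-butyldimethylsilyloxy)-8-oxolindena-4,6-dien-12-oate F1. Slow addition of F1 to Cs2CO3 in MeCN (1 mM, 40 °C) then effects two successive enolate C-alkylations, a classical [3.3]cyclophane-type ring closure. The first alkylation gives the open-chain bromide dimer F2 and the second closes the macrocycle to 21; C11 diastereomers would be separated here.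

Step 5 (gold cycloisomerisation). The doubly allylic tertiary propargylic acetate may ionise or rearrange, the allylic ketal is acid-labile, and the cyclopropane face selectivity is only sterically argued. Fallback, setting out from 6 and coming back at 11: conjugate reduction with [(Ph3P)CuH]6/PhSiH3 gives (2R,3R)-3-(tert-butyldimethylsilyloxy)-4,4-dimethoxy-2-methyl-2-vinylcyclohexan-1-one F3. Treatment with 7 and then Ac2O gives, through the bromomagnesium alkoxide F4, the saturated propargylic acetate F5, a plain 1,5-enyne without the competing allylic system. Cycloisomerisation with PtCl2 in toluene at 80 °C gives the saturated tricyclic ketal F6, which is hydrolysed to the enol acetate ketone F7. IBX in DMSO at 70 °C then introduces the C6=C7 double bond (the only α,β-pair carrying hydrogen) and delivers 11.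

Step 2 (asymmetric vinylation/epoxidation). The enantioselectivity on a cross-conjugated dienone with two sp2 α-carbons is not secured by precedent, and three allylic alkenes compete in the epoxidation. Fallback, setting out from 2 and coming back at 6: the unsubstituted enone double bond of 2 is reduced first ([(Ph3P)CuH]6/PhSiH3) to 4,4-dimethoxy-2-methylcyclohex-2-en-1-one F8, an α-substituted cyclohexenone of the class for which this vinylation/directed epoxidation is established. The same one-pot protocol gives, through the allylic alcohol F9, the epoxy alcohol F10, whose TBSOTf-promoted semipinacol shift gives the saturated ketone F3 described under step 5. IBX dehydrogenation of F3 then returns 6.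

**Further compounds**
F1 | step 8 | methyl (1R,3S,9R,10S)-15-bromo-9-(tert-butyldimethylsilyloxy)-8-oxolindena-4,6-dien-12-oate (C11 epimers) | BrCC1=C2C=C(C(C)C(=O)OC)C(=O)[C@H](O[Si](C)(C)C(C)(C)C)[C@@]2(C)[C@@H]2C[C@H]12
F2 | step 8 | open-chain dimer bromide: unit A (15-bromo, quaternary 11R) joined C11–C15′ to unit B (C11–H ester) | BrCC1=C2C=C([C@](C)(C(=O)OC)CC3=C4C=C(C(C)C(=O)OC)C(=O)[C@H](O[Si](C)(C)C(C)(C)C)[C@@]4(C)[C@@H]4C[C@H]34)C(=O)[C@H](O[Si](C)(C)C(C)(C)C)[C@@]2(C)[C@@H]2C[C@H]12
F3 | step 5 | (2R,3R)-3-(tert-butyldimethylsilyloxy)-4,4-dimethoxy-2-methyl-2-vinylcyclohexan-1-one | O=C1CCC(OC)(OC)[C@H](O[Si](C)(C)C(C)(C)C)[C@@]1(C)C=C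
F4 | step 5 | bromomagnesium (2R,3R)-3-(tert-butyldimethylsilyloxy)-1-ethynyl-4,4-dimethoxy-2-methyl-2-vinylcyclohexan-1-olate (C1 epimers) | C#CC1(O[Mg]Br)CCC(OC)(OC)[C@H](O[Si](C)(C)C(C)(C)C)[C@@]1(C)C=C
F5 | step 5 | (2R,3R)-3-(tert-butyldimethylsilyloxy)-1-ethynyl-4,4-dimethoxy-2-methyl-2-vinylcyclohexyl acetate (C1 epimers) | C#CC1(OC(C)=O)CCC(OC)(OC)[C@H](O[Si](C)(C)C(C)(C)C)[C@@]1(C)C=C
F6 | step 5 | (1R,3S,9R,10S)-4-acetoxy-9-(tert-butyldimethylsilyloxy)-8,8-dimethoxy-11,12,13,15-tetranorlind-4-ene | CC(=O)OC1=C2CCC(OC)(OC)[C@H](O[Si](C)(C)C(C)(C)C)[C@@]2(C)[C@@H]2C[C@H]12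
F7 | step 5 | (1R,3S,9R,10S)-4-acetoxy-9-(tert-butyldimethylsilyloxy)-11,12,13,15-tetranorlind-4-en-8-one | CC(=O)OC1=C2CCC(=O)[C@H](O[Si](C)(C)C(C)(C)C)[C@@]2(C)[C@@H]2C[C@H]12
F8 | step 2 | 4,4-dimethoxy-2-methylcyclohex-2-en-1-one | COC1(OC)CCC(=O)C(C)=C1
F9 | step 2 | (S)-4,4-dimethoxy-2-methyl-1-vinylcyclohex-2-en-1-ol | C=C[C@@]1(O)CCC(OC)(OC)C=C1C
F10 | step 2 | (1S,2S,6R)-5,5-dimethoxy-1-methyl-2-vinyl-7-oxabicyclo[4.1.0]heptan-2-ol | C=C[C@@]1(O)CCC(OC)(OC)[C@@H]2O[C@]12C
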